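The numbers are those of an exercise; the flask was simulated.

Ring closure is slower than dimer formation at this charge, so for your quick number reckon first how much of the charge closes, then how much of that ring stays.

| flask | starting material | time | remark | temperature |
|---|---|---|---|---|
| maple | 2.9 M | 10 min | at 110 °C until 5.0 min, from then on at 85 °C |  |
| alder | 2.9 M | 10 min |  | 85 °C |
| birch | 2.9 M | 10 min |  | 110 °C |

    2 starting material → open dimer (k1 = 0.034 /M/s, Ea1 = 60.0 kJ/mol)
    starting material + ring → side product (k2 = 4.0 × 10⁻⁴ /M/s, Ea2 = 90.0 kJ/mol)
    ring ⇌ isomer of the product (K3 = 1.2, k3 = 6.4 × 10⁻⁴ /s, Ea3 = 104 kJ/mol, ΔH3 = −34.0 kJ/mol)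
    starting material + ring ⇌ idle adduct, settled at all times (K4 = 0.89 /M, ΔH4 = 22.0 kJ/mol)
    starting material → ring (k5 = 0.042 /s, Ea5 = 94.0 kJ/mol)
    starting material + open dimer → open trimer (k6 = 0.13 /M/s, Ea6 = 76.0 kJ/mol)
    (constants at 110 °C)

- percent here means starting material units held: one open dimer or idle adduct or side product counts as two
- percent here means starting material units held: one open trimer counts as three
- what is said of ring includes idle adduct
- for a step with 2 of a species take k times the square, and two of it per event
- the list of constants is for 110 °C, to be carried to other temperatures by the activation energies and enthalpies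
- in an amount of ring, one idle adduct counts as one ring

- the flask with the highest amount of ring, in percent of the starting material charged ("all alike" if they lie within 1.5 percentage points) (maple / alder / birch / all alike)
- final ring, as a percentage of the starting material charged, in maple
- final ring, as a percentage of the starting material charged, in alder
- final ring, as a percentage of the starting material charged, in birch

1. Simplify the open dimer. Its trimer constant 0.13 /M/s is larger than its forming constant 0.034 /M/s, so as a rough assumption, not a proven balance, let each dimer made cost one more starting material. With c for starting material, a for the closing constant 0.042 /s and b for 0.034 /M/s, c then falls as a·c + 3·b·c squared.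

2. Leave out side product, since 0.00116 /s is far below 0.042 /s. Idle adduct counts as ring in the answer, but it also ties up starting material; leave that out as a second rough assumption.

3. Divide closing by the total fall and integrate from the charge down to zero. With x = 3·b·charge/a, which is 7.04 at 110 °C, you get F = ln(1 + x)/x = 29.6%. Call F the closing share: the part of the charge that becomes ring before any leak.

4. Carry x to 85 °C. Closing speeds up by 7.8 on heating and dimer formation by 3.72, less than closing. So cold x is 14.8 and the cold share is 18.6%.

5. Start the leak clock at zero: dimer formation alone halves the charge in 5.07 s, far shorter than the hot stay. Ring then relaxes toward its isomer, and the part kept is g = (1 + K·exp(−r·t))/(1 + K), with K = 1.2 and r = 6.4 × 10⁻⁴ /s·(1 + 1/K). That gives 0.838 after 5.0 min and 0.724 after 10 min.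

6. Freeze the leak in the cold. At 85 °C the same relaxation has a half-life of 126 min, long against the run.

7. Commit: maple 24.8%, birch 21.4%, alder 18.6%. Maple comes first, and birch closes the same share but keeps less.

The forecast names maple, with maple 25%, alder 17% and birch 22%, saying the cooling “largely freezes that loss and leaves maple ahead of birch”; its alder lies below mine.

Maple ends at 25.3%, 0.46 percentage points above closing share times g, with alder at 16.7% and birch at 22.2%. Maple's ring has moved by 5 points at a charge of 2.16 M or of 4.05 M. Now take a neighbour of maple charged with 1.2 M. Its x shrinks to 2.91, its closing share rises to 46.8%, and the same g gives 39.2% ring. That flask ends with 41.4%.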